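**Retrosynthetic overview**

1. Target 26 comes from tetra-O-benzyl phenol 25 by hydrogenolysis of the four benzyl ethers.
2. The strategy rests on ring A: C1 (CH2CH2 bridge to ring B), C2 and C6 (4-hydroxybenzyl), C3 (OH), C4 (H), C5 (OMe), a resorcinol monomethyl ether whose oxygenated carbons C3 and C5 flank the only ring hydrogen. Ring A is opened at C3–C4, C5–C6 and C2–C3 (plus C1–C6, made by the Wolff shift) to diazo enone 17 (C3, C6, C1, C2) and methoxyacetylene 20 (C4, C5).
3. 17 comes from (E)-enone 15 by detrifluoroacetylative diazo transfer; 15 comes from β-ketophosphonate 11 and arylacetaldehyde 14 by Horner–Wadsworth–Emmons olefination.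
4. 11 comes from ring B propylphosphonate 8 and ester 10; 8 comes from 4,4'-methylenediphenol 1 by mono-allylation, Claisen rearrangement, benzylation, hydroboration, iodination and Arbuzov reaction.
5. Ring order: ring B and the three 4-oxybenzyl rings are bought as arenes; ring A is the only ring formed, in step 14.

Key step: step 14

Remark on the chemistry (assumptions): methoxyacetylene is volatile and is assumed to be made and used fresh; the phosphonate is carried as its diethyl ester; 4,4'-methylenediphenol is chosen as the source of ring B because it already holds both phenols and the CH2 bridge.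
Abbreviation used in names: ArB = 2-(benzyloxy)-5-[4-(benzyloxy)benzyl]phenyl (protected ring B with its benzyl arm).
Atom map for ring A: in 17 the carbonyl carbon becomes C3, the diazo carbon C6, the alkene carbon bearing the ring B arm C1 and the alkene CH C2; in 20 the CH becomes C4 and the methoxy carbon C5.

**Route**

Step 1
Reactants: 1 4,4'-methylenediphenol
Product: 2 4-[4-(allyloxy)benzyl]phenol
Conditions: allyl bromide (0.9 equiv), K2CO3 (1.0 equiv), acetone, reflux; chromatography, unreacted 1 recycled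
Reagents that add atoms: allyl bromide, C=CCBr
Why: Williamson ether synthesis on a symmetrical bisphenol, in which a deficiency of the electrophile should hold back the bis-ether and the mono-ether is separated from diol and bis-ether by polarity.

Step 2
Reactants: 2 4-[4-(allyloxy)benzyl]phenol
Product: 3 2-allyl-4-(4-hydroxybenzyl)phenol
Conditions: N,N-diethylaniline, 200 °C, N2
Reagents that add atoms: none
Why: Aromatic Claisen rearrangement ([3,3]-sigmatropic shift, then enolisation) can deliver the allyl group only to an ortho position, since the para position carries the CH2 bridge and the two ortho positions are equivalent.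

Step 3
Reactants: 3 2-allyl-4-(4-hydroxybenzyl)phenol
Product: 4 2-allyl-1-(benzyloxy)-4-[4-(benzyloxy)benzyl]benzene
Conditions: BnBr (2.4 equiv), K2CO3, DMF, 50 °C
Reagents that add atoms: benzyl bromide, BrCc1ccccc1
Why: Double Williamson O-benzylation should cap both phenols as benzyl ethers, which tolerate the later bases, the Arbuzov heating and filtered light and are removed together in the last step.

Step 4
Reactants: 4 2-allyl-1-(benzyloxy)-4-[4-(benzyloxy)benzyl]benzene
Product: 6 3-(ArB)propan-1-ol, via B-alkyl-9-BBN adduct 5 (not isolated)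
Conditions: 9-BBN (1.3 equiv), THF, 0 °C to rt; then NaOH, H2O2, 0 °C to rt
Reagents that add atoms: 9-borabicyclo[3.3.1]nonane, B1C2CCCC1CCC2 (its atoms stay only in intermediate 5); hydrogen peroxide, OO (the hydroxyl oxygen of 6)
Why: Hydroboration–oxidation with a bulky dialkylborane should place boron, and then oxygen, on the terminal carbon of the allyl group (anti-Markovnikov).

Step 5
Reactants: 6 3-(ArB)propan-1-ol
Product: 7 1-(benzyloxy)-4-[4-(benzyloxy)benzyl]-2-(3-iodopropyl)benzene
Conditions: I2, PPh3, imidazole, CH2Cl2, 0 °C to rt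
Reagents that add atoms: iodine, II
Why: Appel-type iodination activates the primary hydroxyl on phosphorus and iodide displaces it by SN2, with no acid that could touch the benzyl ethers.

Step 6
Reactants: 7 1-(benzyloxy)-4-[4-(benzyloxy)benzyl]-2-(3-iodopropyl)benzene
Product: 8 diethyl [3-(ArB)propyl]phosphonate
Conditions: P(OEt)3 (neat, excess), 150 °C, iodoethane distilled off
Reagents that add atoms: triethyl phosphite, CCOP(OCC)OCC
Why: Michaelis–Arbuzov reaction of an unhindered primary iodide, in which the phosphite attacks by SN2 and iodide then removes one ethyl group.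

Step 7
Reactants: 9 methyl 3-(4-hydroxyphenyl)propanoate
Product: 10 methyl 3-[4-(benzyloxy)phenyl]propanoate
Conditions: BnBr (1.1 equiv), K2CO3, acetone, reflux
Reagents that add atoms: benzyl bromide, BrCc1ccccc1
Why: Williamson O-benzylation of the phenol under carbonate conditions that leave the methyl ester untouched.

Step 8
Reactants: 8 diethyl [3-(ArB)propyl]phosphonate; 10 methyl 3-[4-(benzyloxy)phenyl]propanoate
Product: 11 diethyl {6-(ArB)-1-[4-(benzyloxy)phenyl]-3-oxohexan-4-yl}phosphonate (racemic)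
Conditions: LiN(i-Pr)2 (2.2 equiv) added to 8 and 10 (1.1 equiv) in THF, −78 to 0 °C; aq NH4Cl
Reagents that add atoms: none
Why: Claisen-type acylation of the α-lithiated phosphonate by the methyl ester, pulled forward by deprotonation of the β-ketophosphonate by the second equivalent of base, should join the ring B arm to the acyl arm; the new P–CH stereocentre is racemic and becomes sp2 in step 11.

Step 9
Reactants: 12 2-(4-hydroxyphenyl)ethanol
Product: 13 2-[4-(benzyloxy)phenyl]ethanol
Conditions: BnBr (1.05 equiv), K2CO3, acetone, reflux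
Reagents that add atoms: benzyl bromide, BrCc1ccccc1
Why: Williamson etherification in which carbonate ionises only the phenol, so the primary alcohol stays free.

Step 10
Reactants: 13 2-[4-(benzyloxy)phenyl]ethanol
Product: 14 2-[4-(benzyloxy)phenyl]acetaldehyde
Conditions: Dess–Martin periodinane (1.2 equiv), NaHCO3, CH2Cl2, 0 °C to rt; used at once without chromatography
Reagents that add atoms: none
Why: Dess–Martin oxidation stops at the aldehyde under buffered, non-basic conditions, which suits an enolisable arylacetaldehyde.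

Step 11
Reactants: 11 diethyl {6-(ArB)-1-[4-(benzyloxy)phenyl]-3-oxohexan-4-yl}phosphonate; 14 2-[4-(benzyloxy)phenyl]acetaldehyde
Product: 15 (E)-4-[2-(ArB)ethyl]-1,6-bis[4-(benzyloxy)phenyl]hex-4-en-3-one
Conditions: Ba(OH)2 (activated, 0.8 equiv), THF, rt; then 14 (1.3 equiv), THF/H2O (40:1), 0 °C to rt
Reagents that add atoms: none
Why: Horner–Wadsworth–Emmons olefination of an α-branched β-ketophosphonate under mild Ba(OH)2 activation should give the trisubstituted enone with the acyl group trans to the new CH2Ar substituent (E), the geometry that keeps the larger groups apart in the elimination.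

Step 12
Reactants: 15 (E)-4-[2-(ArB)ethyl]-1,6-bis[4-(benzyloxy)phenyl]hex-4-en-3-one
Product: 17 (E)-2-diazo-4-[2-(ArB)ethyl]-1,6-bis[4-(benzyloxy)phenyl]hex-4-en-3-one, via trifluoroacetyl diketone 16 (not isolated)
Conditions: LiN(SiMe3)2 (1.1 equiv), THF, −78 °C; CF3CO2CH2CF3 (1.2 equiv), −78 °C; aq HCl work-up, crude 16 taken on; MsN3 (1.5 equiv), Et3N (1.5 equiv), H2O (1 equiv), MeCN, rt
Reagents that add atoms: 2,2,2-trifluoroethyl trifluoroacetate, O=C(OCC(F)(F)F)C(F)(F)F (trifluoroacetyl group of intermediate 16 only); methanesulfonyl azide, CS(=O)(=O)N=[N+]=[N-] (the two diazo nitrogens of 17)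
Why: Detrifluoroacetylative (deacylative Regitz-type) diazo transfer, in which kinetic deprotonation at the saturated α'-CH2 (the γ-CH2 lies trans to the carbonyl and out of reach of the coordinated base) is followed by trifluoroacetylation, and the activated CH then takes the diazo group while the trifluoroacetyl group leaves on the sulfonamide nitrogen.

Step 13
Reactants: 18 chloroacetaldehyde dimethyl acetal
Product: 20 methoxyacetylene, via sodium methoxyacetylide 19 (not isolated)
Conditions: NaNH2 (3.1 equiv), liquid NH3, −33 °C; NH3 evaporated; cold saturated aq NaCl, −20 °C; distilled into a −78 °C trap and kept as a cold ClCH2CH2Cl solution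
Reagents that add atoms: sodium amide, [Na+].[NH2-] (sodium of intermediate 19 only)
Why: Double elimination (HCl, then methanol) from the chloroacetal by amide base gives the alkynyl ether, held as its sodium acetylide until the aqueous quench releases the volatile alkyne.

Step 14
Reactants: 17 (E)-2-diazo-4-[2-(ArB)ethyl]-1,6-bis[4-(benzyloxy)phenyl]hex-4-en-3-one; 20 methoxyacetylene
Product: 25 2,4-bis[4-(benzyloxy)benzyl]-3-[2-(ArB)ethyl]-5-methoxyphenol, via vinylketene 21 (not isolated), via vinylcyclobutenone 22 (not isolated), via dienylketene 23 (not isolated), via cyclohexadienone 24 (not isolated)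
Conditions: 20 (4 equiv), degassed ClCH2CH2Cl, sealed Pyrex tube, hν (medium-pressure Hg lamp, λ > 300 nm), 20 °C until 17 is consumed; then 80 °C
Reagents that add atoms: none
Why: Light-induced loss of N2 from 17 with concerted migration of the alkenyl carbon C1 from the carbonyl carbon to the diazo carbon (photochemical Wolff rearrangement, forming C1–C6) should give vinylketene 21, as in the Danheiser benzannulation of α'-diazo enones with alkoxyalkynes, the closest known reaction type, of which an alkyl-bearing diazo carbon and this degree of substitution are demanding cases. The ketene C=C then adds methoxyacetylene 20 in a (2+2) cycloaddition (C3–C4 and C5–C6) to give cyclobutenone 22, whose four-electron conrotatory ring opening is reversible and feeds dienylketene 23 with the ketene and alkenyl arms cis. Ring A closes by thermal six-electron disrotatory electrocyclisation of 23 (C2–C3) to dienone 24, and enolisation gives phenol 25. No stereocentre survives, since the quaternary carbon of 22 and the sp3 carbon of 24 form as racemates and are erased by ring opening and by aromatisation. The step needs the unsubstituted alkyne carbon to bond to the ketene carbonyl carbon, which the polarisation of the ynol ether secures (nucleophilic CH terminus onto the electrophilic ketene carbon), so that the ketene oxygen ends as the free C3 hydroxyl and the alkyne delivers C4–H and C5–OMe. It also needs the Wolff shift to outrun the 1,2-hydrogen shift from the benzylic CH2 on the diazo carbon, which direct irradiation above 300 nm (outside the alkoxyarene absorption) is chosen to favour, and the E alkene of 17 places hydrogen, not the benzyl group, inside the electrocyclisation.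

Step 15
Reactants: 25 2,4-bis[4-(benzyloxy)benzyl]-3-[2-(ArB)ethyl]-5-methoxyphenol
Product: 26 2,4-bis(4-hydroxybenzyl)-3-{2-[2-hydroxy-5-(4-hydroxybenzyl)phenyl]ethyl}-5-methoxyphenol
Conditions: H2 (1 atm), Pd on carbon (10% Pd/C), EtOAc/MeOH (1:1), rt
Reagents that add atoms: none
Why: Catalytic hydrogenolysis cleaves the four O-benzyl C–O bonds, while the diarylmethane C–C bonds, the aryl methyl ether and the arene rings should stay intact under these mild conditions.

**Compound list**

1 | 4,4'-methylenediphenol | Oc1ccc(Cc2ccc(O)cc2)cc1 | starting material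
2 | 4-[4-(allyloxy)benzyl]phenol | C=CCOc1ccc(Cc2ccc(O)cc2)cc1 | intermediate
3 | 2-allyl-4-(4-hydroxybenzyl)phenol | C=CCc1cc(Cc2ccc(O)cc2)ccc1O | intermediate
4 | 2-allyl-1-(benzyloxy)-4-[4-(benzyloxy)benzyl]benzene | C=CCc1cc(Cc2ccc(OCc3ccccc3)cc2)ccc1OCc1ccccc1 | intermediate
5 | 9-[3-(ArB)propyl]-9-borabicyclo[3.3.1]nonane | C(CCc1cc(Cc2ccc(OCc3ccccc3)cc2)ccc1OCc1ccccc1)B1C2CCCC1CCC2 | intermediate (not isolated)
6 | 3-{2-(benzyloxy)-5-[4-(benzyloxy)benzyl]phenyl}propan-1-ol | OCCCc1cc(Cc2ccc(OCc3ccccc3)cc2)ccc1OCc1ccccc1 | intermediate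
7 | 1-(benzyloxy)-4-[4-(benzyloxy)benzyl]-2-(3-iodopropyl)benzene | ICCCc1cc(Cc2ccc(OCc3ccccc3)cc2)ccc1OCc1ccccc1 | intermediate
8 | diethyl (3-{2-(benzyloxy)-5-[4-(benzyloxy)benzyl]phenyl}propyl)phosphonate | CCOP(=O)(OCC)CCCc1cc(Cc2ccc(OCc3ccccc3)cc2)ccc1OCc1ccccc1 | intermediate
9 | methyl 3-(4-hydroxyphenyl)propanoate | COC(=O)CCc1ccc(O)cc1 | starting material
10 | methyl 3-[4-(benzyloxy)phenyl]propanoate | COC(=O)CCc1ccc(OCc2ccccc2)cc1 | intermediate
11 | diethyl {6-(ArB)-1-[4-(benzyloxy)phenyl]-3-oxohexan-4-yl}phosphonate, racemic | CCOP(=O)(OCC)C(CCc1cc(Cc2ccc(OCc3ccccc3)cc2)ccc1OCc1ccccc1)C(=O)CCc1ccc(OCc2ccccc2)cc1 | intermediate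
12 | 2-(4-hydroxyphenyl)ethanol | OCCc1ccc(O)cc1 | starting material
13 | 2-[4-(benzyloxy)phenyl]ethanol | OCCc1ccc(OCc2ccccc2)cc1 | intermediate
14 | 2-[4-(benzyloxy)phenyl]acetaldehyde | O=CCc1ccc(OCc2ccccc2)cc1 | intermediate
15 | (E)-4-[2-(ArB)ethyl]-1,6-bis[4-(benzyloxy)phenyl]hex-4-en-3-one | O=C(CCc1ccc(OCc2ccccc2)cc1)/C(CCc1cc(Cc2ccc(OCc3ccccc3)cc2)ccc1OCc1ccccc1)=C/Cc1ccc(OCc2ccccc2)cc1 | intermediate
16 | (E)-3-[4-(benzyloxy)benzyl]-5-[2-(ArB)ethyl]-7-[4-(benzyloxy)phenyl]-1,1,1-trifluorohept-5-ene-2,4-dione, racemic | O=C(C(Cc1ccc(OCc2ccccc2)cc1)C(=O)C(F)(F)F)/C(CCc1cc(Cc2ccc(OCc3ccccc3)cc2)ccc1OCc1ccccc1)=C/Cc1ccc(OCc2ccccc2)cc1 | intermediate (not isolated)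
17 | (E)-2-diazo-4-[2-(ArB)ethyl]-1,6-bis[4-(benzyloxy)phenyl]hex-4-en-3-one | [N-]=[N+]=C(Cc1ccc(OCc2ccccc2)cc1)C(=O)/C(CCc1cc(Cc2ccc(OCc3ccccc3)cc2)ccc1OCc1ccccc1)=C/Cc1ccc(OCc2ccccc2)cc1 | intermediate
18 | chloroacetaldehyde dimethyl acetal (2-chloro-1,1-dimethoxyethane) | COC(CCl)OC | starting material
19 | sodium methoxyacetylide | COC#[C-].[Na+] | intermediate (not isolated)
20 | methoxyacetylene | COC#C | intermediate
21 | (E)-2-[4-(benzyloxy)benzyl]-3-[2-(ArB)ethyl]-5-[4-(benzyloxy)phenyl]penta-1,3-dien-1-one (vinylketene) | O=C=C(Cc1ccc(OCc2ccccc2)cc1)/C(CCc1cc(Cc2ccc(OCc3ccccc3)cc2)ccc1OCc1ccccc1)=C/Cc1ccc(OCc2ccccc2)cc1 | intermediate (not isolated)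
22 | 4-[4-(benzyloxy)benzyl]-3-methoxy-4-{(E)-1-(ArB)-5-[4-(benzyloxy)phenyl]pent-3-en-3-yl}cyclobut-2-en-1-one, racemic | COC1=CC(=O)C1(Cc1ccc(OCc2ccccc2)cc1)/C(CCc1cc(Cc2ccc(OCc3ccccc3)cc2)ccc1OCc1ccccc1)=C/Cc1ccc(OCc2ccccc2)cc1 | intermediate (not isolated)
23 | 4-[4-(benzyloxy)benzyl]-5-[2-(ArB)ethyl]-3-methoxy-7-[4-(benzyloxy)phenyl]hepta-1,3,5-trien-1-one, ketene carbon C2 and C5 cis across C3=C4, 5E (dienylketene) | O=C=C/C(OC)=C(Cc1ccc(OCc2ccccc2)cc1)\C(CCc1cc(Cc2ccc(OCc3ccccc3)cc2)ccc1OCc1ccccc1)=C\Cc1ccc(OCc2ccccc2)cc1 | intermediate (not isolated)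
24 | 4,6-bis[4-(benzyloxy)benzyl]-5-[2-(ArB)ethyl]-3-methoxycyclohexa-2,4-dien-1-one, racemic | COC1=CC(=O)C(Cc2ccc(OCc3ccccc3)cc2)C(CCc2cc(Cc3ccc(OCc4ccccc4)cc3)ccc2OCc2ccccc2)=C1Cc1ccc(OCc2ccccc2)cc1 | intermediate (not isolated)
25 | 2,4-bis[4-(benzyloxy)benzyl]-3-[2-(ArB)ethyl]-5-methoxyphenol | COc1cc(O)c(Cc2ccc(OCc3ccccc3)cc2)c(CCc2cc(Cc3ccc(OCc4ccccc4)cc3)ccc2OCc2ccccc2)c1Cc1ccc(OCc2ccccc2)cc1 | intermediate
26 | 2,4-bis(4-hydroxybenzyl)-3-{2-[2-hydroxy-5-(4-hydroxybenzyl)phenyl]ethyl}-5-methoxyphenol | COc1cc(O)c(Cc2ccc(O)cc2)c(CCc2cc(Cc3ccc(O)cc3)ccc2O)c1Cc1ccc(O)cc1 | target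

**Step count**

Total steps: 15.
Longest linear sequence: 11 steps (1, 2, 3, 4, 5, 6, 8, 11, 12, 14, 15) from 4,4'-methylenediphenol.

**Steps most likely to fail**

1. Step 14 (benzannulation).
What may go wrong: after N2 loss a hydrogen of the benzylic CH2 on the diazo carbon may shift faster than the alkenyl group, leading to a cross-conjugated dienone instead of the ketene. The fully substituted ketene may also add the alkyne too slowly and be lost to dimerisation or to acylation of the product phenol, and the six arene rings may screen the light.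
Fallback: run the annulation on a diazomethyl ketone, which has no substituent on the diazo carbon, and attach the C6 arm afterwards by cross-coupling. It sets out from 8. Lithiation (n-BuLi, THF, −78 °C) and acylation with N-methoxy-N-methylacetamide would give diethyl [5-(ArB)-2-oxopentan-3-yl]phosphonate F1. Olefination of F1 with 14 as in step 11 would give (E)-3-[2-(ArB)ethyl]-5-[4-(benzyloxy)phenyl]pent-3-en-2-one F2, and diazo transfer as in step 12 would give (E)-1-diazo-3-[2-(ArB)ethyl]-5-[4-(benzyloxy)phenyl]pent-3-en-2-one F3. Irradiation of F3 with 20 as in step 14 would give 2-[4-(benzyloxy)benzyl]-3-[2-(ArB)ethyl]-5-methoxyphenol F4, which lacks only the C6 arm. N-Bromosuccinimide (1 equiv, MeCN, −20 °C) should brominate para to the hydroxyl, the position para to the methoxyl being blocked, to give 4-bromo-2-[4-(benzyloxy)benzyl]-3-[2-(ArB)ethyl]-5-methoxyphenol F5. Negishi coupling of F5 with [4-(benzyloxy)benzyl]zinc chloride F6 (from 4-(benzyloxy)benzyl chloride, Zn dust and LiCl; used in excess to absorb the phenol proton) under Pd(OAc)2 and SPhos in THF at 60 °C would come back to the route at 25.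

2. Step 11 (Horner–Wadsworth–Emmons olefination).
What may go wrong: the arylacetaldehyde may enolise and condense with itself under base, the α-branched phosphonate anion may add slowly, and base may move the new double bond out of conjugation with the ketone into conjugation with the aryl ring.
Fallback: make the trisubstituted alkene by a base-free Wittig reaction of an ester-stabilised ylide and build the ketone afterwards. It sets out from 7. PPh3 in MeCN at reflux would give [3-(ArB)propyl]triphenylphosphonium iodide F7. Treatment with NaN(SiMe3)2, then ClCO2Et, then a second equivalent of NaN(SiMe3)2 (THF, −78 to 0 °C) would give ethyl 4-(ArB)-2-(triphenylphosphoranylidene)butanoate F8. Heating F8 with 14 in toluene at 90 °C without added base would give ethyl (E)-2-[2-(ArB)ethyl]-4-[4-(benzyloxy)phenyl]but-2-enoate F9. AlMe3 with MeNH(OMe)·HCl in CH2Cl2 would give (E)-2-[2-(ArB)ethyl]-4-[4-(benzyloxy)phenyl]-N-methoxy-N-methylbut-2-enamide F10. Addition of 2-[4-(benzyloxy)phenyl]ethylmagnesium bromide F11 (from 1-(benzyloxy)-4-(2-bromoethyl)benzene and Mg) in THF at −40 °C would come back to the route at 15.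

3. Step 12 (diazo transfer).
What may go wrong: the base may remove a γ-proton (benzylic and vinylogous) instead of an α'-proton, so that a dienolate is acylated at the wrong carbon or the alkene geometry is scrambled; trifluoroacetylation of the hindered internal enolate may also stay incomplete.
Fallback: install the diazo group before the alkene exists. It sets out from 11. Dianion formation (NaH, then n-BuLi, THF, 0 to −78 °C) and reaction of the more reactive terminal carbanion (the ketone α'-carbon) with CF3CO2CH2CF3 would give crude diethyl {7-(ArB)-3-[4-(benzyloxy)benzyl]-1,1,1-trifluoro-2,4-dioxoheptan-5-yl}phosphonate F12. Its 1,3-diketone CH is by far the most acidic site, so MsN3 and Et3N in MeCN would give diethyl {6-(ArB)-2-diazo-1-[4-(benzyloxy)phenyl]-3-oxohexan-4-yl}phosphonate F13. Olefination of F13 with 14 (Ba(OH)2, wet THF) would come back to the route at 17, without passing through 15.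

**Further compounds**

F1 | step 14 | diethyl [5-(ArB)-2-oxopentan-3-yl]phosphonate | CCOP(=O)(OCC)C(CCc1cc(Cc2ccc(OCc3ccccc3)cc2)ccc1OCc1ccccc1)C(C)=O
F2 | step 14 | (E)-3-[2-(ArB)ethyl]-5-[4-(benzyloxy)phenyl]pent-3-en-2-one | CC(=O)/C(CCc1cc(Cc2ccc(OCc3ccccc3)cc2)ccc1OCc1ccccc1)=C/Cc1ccc(OCc2ccccc2)cc1
F3 | step 14 | (E)-1-diazo-3-[2-(ArB)ethyl]-5-[4-(benzyloxy)phenyl]pent-3-en-2-one | [N-]=[N+]=CC(=O)/C(CCc1cc(Cc2ccc(OCc3ccccc3)cc2)ccc1OCc1ccccc1)=C/Cc1ccc(OCc2ccccc2)cc1
F4 | step 14 | 2-[4-(benzyloxy)benzyl]-3-[2-(ArB)ethyl]-5-methoxyphenol | COc1cc(O)c(Cc2ccc(OCc3ccccc3)cc2)c(CCc2cc(Cc3ccc(OCc4ccccc4)cc3)ccc2OCc2ccccc2)c1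
F5 | step 14 | 4-bromo-2-[4-(benzyloxy)benzyl]-3-[2-(ArB)ethyl]-5-methoxyphenol | COc1cc(O)c(Cc2ccc(OCc3ccccc3)cc2)c(CCc2cc(Cc3ccc(OCc4ccccc4)cc3)ccc2OCc2ccccc2)c1Br
F6 | step 14 | [4-(benzyloxy)benzyl]zinc chloride | Cl[Zn]Cc1ccc(OCc2ccccc2)cc1
F7 | step 11 | [3-(ArB)propyl]triphenylphosphonium iodide | [I-].c1ccc(cc1)[P+](c1ccccc1)(c1ccccc1)CCCc1cc(Cc2ccc(OCc3ccccc3)cc2)ccc1OCc1ccccc1
F8 | step 11 | ethyl 4-(ArB)-2-(triphenylphosphoranylidene)butanoate | CCOC(=O)C(CCc1cc(Cc2ccc(OCc3ccccc3)cc2)ccc1OCc1ccccc1)=P(c1ccccc1)(c1ccccc1)c1ccccc1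
F9 | step 11 | ethyl (E)-2-[2-(ArB)ethyl]-4-[4-(benzyloxy)phenyl]but-2-enoate | CCOC(=O)/C(CCc1cc(Cc2ccc(OCc3ccccc3)cc2)ccc1OCc1ccccc1)=C/Cc1ccc(OCc2ccccc2)cc1
F10 | step 11 | (E)-2-[2-(ArB)ethyl]-4-[4-(benzyloxy)phenyl]-N-methoxy-N-methylbut-2-enamide | CON(C)C(=O)/C(CCc1cc(Cc2ccc(OCc3ccccc3)cc2)ccc1OCc1ccccc1)=C/Cc1ccc(OCc2ccccc2)cc1
F11 | step 11 | 2-[4-(benzyloxy)phenyl]ethylmagnesium bromide | Br[Mg]CCc1ccc(OCc2ccccc2)cc1
F12 | step 12 | diethyl {7-(ArB)-3-[4-(benzyloxy)benzyl]-1,1,1-trifluoro-2,4-dioxoheptan-5-yl}phosphonate | CCOP(=O)(OCC)C(CCc1cc(Cc2ccc(OCc3ccccc3)cc2)ccc1OCc1ccccc1)C(=O)C(Cc1ccc(OCc2ccccc2)cc1)C(=O)C(F)(F)F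
F13 | step 12 | diethyl {6-(ArB)-2-diazo-1-[4-(benzyloxy)phenyl]-3-oxohexan-4-yl}phosphonate | CCOP(=O)(OCC)C(CCc1cc(Cc2ccc(OCc3ccccc3)cc2)ccc1OCc1ccccc1)C(=O)C(=[N+]=[N-])Cc1ccc(OCc2ccccc2)cc1
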